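**Strategy.** The cyclopentane is opened at C3–C3a (azulene numbering), the bond between the tertiary carbinol and the ring-fusion methine, as a retro-aldol towards a C4 ketone, the carbon that later carries the ester. This exposes a hidden symmetry of the seven-membered ring: C4 is flanked by two methyl-bearing carbons, C8a and C6, so the ring derives from C2-symmetric 3,6-dimethylcyclohepta-2,6-dienone. Asymmetric conjugate addition of a masked 3-oxoalkyl Grignard reagent sets quaternary C8a; the key step, an intramolecular aldol of the unmasked 1,6-diketone, then closes the five-membered ring last and sets C3 and C3a in one operation. Hydroxyl-directed reduction, esterification and allylic oxidation at C7 complete the target.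

Key step: step 6

Remarks on the chemistry:
- Azulene numbering is used for the bicycles (C1, C2, C3, C3a, C8a = five-membered ring; C3a, C4–C8, C8a = seven-membered ring). "β" is the face of the C8a methyl group.
- The enantiomer of the chiral NHC ligand in step 5 is assumed to be the one that delivers the S-configured quaternary centre.
- Compounds 2, 7 and 15 are taken as commercial.

**Step 1**
Reactants: 1 2,5-dimethylfuran; 2 1,1,3,3-tetrabromopropan-2-one
Product: 4 meso-1,5-dimethyl-8-oxabicyclo[3.2.1]oct-6-en-3-one, via dibromo cycloadduct 3 (not isolated)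
Conditions: Zn–Cu couple, B(OEt)3, THF, −10 → 23 °C; then Zn–Cu couple, NH4Cl, MeOH, 23 °C
Reagents that add atoms: none
Why: Zinc reduces 2 to the dibromo-oxyallyl cation, which adds to the furan diene in a [4+3] cycloaddition, and zinc/NH4Cl then removes both α-bromines; the bridged bicycle can only form with the two methyl bridgeheads cis, so the product is meso.

**Step 2**
Reactants: 4 meso-1,5-dimethyl-8-oxabicyclo[3.2.1]oct-6-en-3-one
Product: 5 meso-1,5-dimethyl-8-oxabicyclo[3.2.1]octan-3-one
Conditions: H2 (1 atm), Pd/C, EtOAc, 23 °C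
Reagents that add atoms: none
Why: Heterogeneous hydrogenation saturates the strained disubstituted alkene and leaves the ketone untouched; no new stereocentre is formed.

**Step 3**
Reactants: 5 meso-1,5-dimethyl-8-oxabicyclo[3.2.1]octan-3-one
Product: 6 3,6-dimethylcyclohepta-2,6-dien-1-one
Conditions: TsOH·H2O (10 mol %), toluene, reflux, Dean–Stark trap
Reagents that add atoms: none
Why: Acid-catalysed double β-elimination (retro-oxa-Michael opening of the ether bridge, then dehydration of the tertiary β-hydroxy ketone) is the reverse of the known hydration–cyclisation of cross-conjugated dienones and is driven by azeotropic removal of water; the product is achiral.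

**Step 4**
Reactants: 7 4-methylpent-1-en-3-one (isopropyl vinyl ketone)
Product: 9 2-(2-bromoethyl)-2-(propan-2-yl)-1,3-dioxolane, via bromo ketone 8 (not isolated)
Conditions: HBr (gas), CH2Cl2, 0 °C; then ethylene glycol, TsOH (cat.), benzene, reflux, Dean–Stark trap
Reagents that add atoms: hydrogen bromide, Br; ethylene glycol, OCCO
Why: Conjugate hydrobromination of the enone followed by acid-catalysed ketalisation is the standard route to ketal-protected 3-oxoalkyl bromides; no stereocentre is formed.

**Step 5**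
Reactants: 9 2-(2-bromoethyl)-2-(propan-2-yl)-1,3-dioxolane; 6 3,6-dimethylcyclohepta-2,6-dien-1-one
Product: 11 (6S)-3,6-dimethyl-6-{2-[2-(propan-2-yl)-1,3-dioxolan-2-yl]ethyl}cyclohept-2-en-1-one, via Grignard reagent 10 (not isolated)
Conditions: Mg, Et2O, 35 °C; then 6, Cu(OTf)2 (3 mol %), C2-symmetric chiral 4,5-diphenylimidazolinium salt (NHC precursor, 4 mol %), Et2O, −30 °C; aq NH4Cl
Reagents that add atoms: none
Why: Copper–NHC-catalysed asymmetric conjugate addition of Grignard reagents to β-methyl cycloalkenones is an established route to quaternary centres; the two β-carbons of 6 are equivalent through its C2 axis, so the chiral catalyst only has to select the π-face (which sets C6 as S), and the magnesium dienolate formed cannot add a second time.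

**Step 6 (key step)**
Reactants: 11 (6S)-3,6-dimethyl-6-{2-[2-(propan-2-yl)-1,3-dioxolan-2-yl]ethyl}cyclohept-2-en-1-one
Product: 13 (3R,3aR,8aS)-3-hydroxy-6,8a-dimethyl-3-(propan-2-yl)-2,3,3a,7,8,8a-hexahydroazulen-4(1H)-one (trans-fused; 3-OH on the β face), via diketone 12 (not isolated)
Conditions: TsOH·H2O (10 mol %), THF/H2O (4:1), 40 °C; then KOH (0.5 equiv), MeOH, 0 °C
Reagents that add atoms: water, O
Why: Mild acid unmasks the isopropyl ketone, and base then forms the cross-conjugated α′-enolate at C7 of the cycloheptenone (the future ring-fusion carbon C3a), which adds to the side-chain ketone in an intramolecular aldol reaction. The closest known reaction type is the aldol stage of the classical cyclopentene annulation (conjugate addition of a masked 3-oxoalkyl Grignard reagent, then aldol closure), stopped here before dehydration by working cold with dilute hydroxide. The cyclopentane closes in the 5-(enolexo)-exo-trig mode and forms the most congested bond of the target, C3–C3a. The kinetic closure should be cis-fused, but C3a stays epimerisable (α to the ketone) and the aldol is reversible, so the ring fusion is set under thermodynamic control, where hydroazulenones with the carbonyl in the seven-membered ring next to the fusion are expected to favour the trans isomer (C3a–H anti to the C8a methyl). The carbinol centre C3 follows from the same equilibration: the hydroxyl sits syn to the ring carbonyl (internal hydrogen bond) and the isopropyl group points away from it. The step needs enolisation towards C7 and no dehydration; the competing aldol of the isopropyl-ketone enolate onto the enone carbonyl would give a strained bridged ketol without enone conjugation, which should revert under the same conditions.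

**Step 7**
Reactants: 13 (3R,3aR,8aS)-3-hydroxy-6,8a-dimethyl-3-(propan-2-yl)-2,3,3a,7,8,8a-hexahydroazulen-4(1H)-one
Product: 14 (3R,3aS,4S,8aS)-6,8a-dimethyl-3-(propan-2-yl)-1,2,3,3a,4,7,8,8a-octahydroazulene-3,4-diol
Conditions: Me4NBH(OAc)3, MeCN/AcOH (1:1), −30 °C
Reagents that add atoms: none
Why: In this Evans–Saksena reduction the tertiary C3 hydroxyl exchanges onto boron and delivers hydride intramolecularly to the C4 carbonyl from the β face, on which C3 sits, giving the 4α-alcohol (1,3-anti diol) without touching the enone double bond.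

**Step 8**
Reactants: 14 (3R,3aS,4S,8aS)-6,8a-dimethyl-3-(propan-2-yl)-1,2,3,3a,4,7,8,8a-octahydroazulene-3,4-diol; 15 (2E)-3-[4-(acetyloxy)phenyl]prop-2-enoic acid (4-acetoxycinnamic acid)
Product: 16 (3R,3aS,4S,8aS)-3-hydroxy-6,8a-dimethyl-3-(propan-2-yl)-1,2,3,3a,4,7,8,8a-octahydroazulen-4-yl (2E)-3-[4-(acetyloxy)phenyl]prop-2-enoate
Conditions: DCC, DMAP (cat.), CH2Cl2, 0 → 23 °C
Reagents that add atoms: none
Why: Steglich esterification acylates only the secondary allylic C4 hydroxyl, the tertiary C3 hydroxyl being too hindered, and the configuration at C4 is retained.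

**Step 9**
Reactants: 16 (3R,3aS,4S,8aS)-3-hydroxy-6,8a-dimethyl-3-(propan-2-yl)-1,2,3,3a,4,7,8,8a-octahydroazulen-4-yl (2E)-3-[4-(acetyloxy)phenyl]prop-2-enoate
Product: 18 (3R,3aS,4S,8aR)-3-hydroxy-6,8a-dimethyl-7-oxo-3-(propan-2-yl)-1,2,3,3a,4,7,8,8a-octahydroazulen-4-yl (2E)-3-[4-(acetyloxy)phenyl]prop-2-enoate, via allylic alcohol 17 (not isolated)
Conditions: SeO2 (0.5 equiv), t-BuOOH, CH2Cl2, 23 °C; then Dess–Martin periodinane, CH2Cl2, 0 °C
Reagents that add atoms: selenium dioxide, O=[Se]=O (oxygen donor, turned over by the hydroperoxide); tert-butyl hydroperoxide, CC(C)(C)OO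
Why: In the Riley oxidation selenium adds to the less substituted alkene carbon C5 (ene reaction), and the [2,3] shift then oxygenates the ring methylene C7 on the methyl-bearing alkene carbon; Dess–Martin oxidation of the transient allylic alcohol gives the enone, while the acyloxy-bearing C4–H, the cinnamate alkene and the tertiary alcohol should not react.

**Step 10**
Reactants: 18 (3R,3aS,4S,8aR)-3-hydroxy-6,8a-dimethyl-7-oxo-3-(propan-2-yl)-1,2,3,3a,4,7,8,8a-octahydroazulen-4-yl (2E)-3-[4-(acetyloxy)phenyl]prop-2-enoate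
Product: 19 (3R,3aS,4S,8aR)-3-hydroxy-6,8a-dimethyl-7-oxo-3-(propan-2-yl)-1,2,3,3a,4,7,8,8a-octahydroazulen-4-yl (2E)-3-(4-hydroxyphenyl)prop-2-enoate (CNP0310968.1)
Conditions: NH4OAc, MeOH, 23 °C
Reagents that add atoms: none
Why: Aryl acetates undergo neutral methanolysis much faster than the hindered cinnamate ester, so the phenol is freed without disturbing the γ-acyloxy enone.

**Compound list**
1 | 2,5-dimethylfuran | Cc1ccc(C)o1 | starting material
2 | 1,1,3,3-tetrabromopropan-2-one | BrC(Br)C(=O)C(Br)Br | starting material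
3 | 2,4-dibromo-1,5-dimethyl-8-oxabicyclo[3.2.1]oct-6-en-3-one (mixture at the CHBr centres) | C[C@@]12C(Br)C(=O)C(Br)[C@@](C)(O1)C=C2 | intermediate
4 | meso-1,5-dimethyl-8-oxabicyclo[3.2.1]oct-6-en-3-one | C[C@@]12CC(=O)C[C@@](C)(O1)C=C2 | intermediate
5 | meso-1,5-dimethyl-8-oxabicyclo[3.2.1]octan-3-one | C[C@@]12CC(=O)C[C@@](C)(O1)CC2 | intermediate
6 | 3,6-dimethylcyclohepta-2,6-dien-1-one | CC1=CC(=O)C=C(C)CC1 | intermediate
7 | 4-methylpent-1-en-3-one | C=CC(=O)C(C)C | starting material
8 | 1-bromo-4-methylpentan-3-one | BrCCC(=O)C(C)C | intermediate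
9 | 2-(2-bromoethyl)-2-(propan-2-yl)-1,3-dioxolane | BrCCC1(OCCO1)C(C)C | intermediate
10 | {2-[2-(propan-2-yl)-1,3-dioxolan-2-yl]ethyl}magnesium bromide | Br[Mg]CCC1(OCCO1)C(C)C | intermediate
11 | (6S)-3,6-dimethyl-6-{2-[2-(propan-2-yl)-1,3-dioxolan-2-yl]ethyl}cyclohept-2-en-1-one | CC1=CC(=O)C[C@](C)(CCC2(OCCO2)C(C)C)CC1 | intermediate
12 | (6S)-3,6-dimethyl-6-(4-methyl-3-oxopentyl)cyclohept-2-en-1-one | CC1=CC(=O)C[C@](C)(CCC(=O)C(C)C)CC1 | intermediate
13 | (3R,3aR,8aS)-3-hydroxy-6,8a-dimethyl-3-(propan-2-yl)-2,3,3a,7,8,8a-hexahydroazulen-4(1H)-one | CC1=CC(=O)[C@@H]2[C@](C)(CC[C@@]2(O)C(C)C)CC1 | intermediate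
14 | (3R,3aS,4S,8aS)-6,8a-dimethyl-3-(propan-2-yl)-1,2,3,3a,4,7,8,8a-octahydroazulene-3,4-diol | CC1=C[C@H](O)[C@@H]2[C@](C)(CC[C@@]2(O)C(C)C)CC1 | intermediate
15 | (2E)-3-[4-(acetyloxy)phenyl]prop-2-enoic acid | CC(=O)Oc1ccc(/C=C/C(=O)O)cc1 | starting material
16 | (3R,3aS,4S,8aS)-3-hydroxy-6,8a-dimethyl-3-(propan-2-yl)-1,2,3,3a,4,7,8,8a-octahydroazulen-4-yl (2E)-3-[4-(acetyloxy)phenyl]prop-2-enoate | CC1=C[C@H](OC(=O)/C=C/c2ccc(OC(C)=O)cc2)[C@@H]2[C@](C)(CC[C@@]2(O)C(C)C)CC1 | intermediate
17 | 7-hydroxy derivative of 16 (mixture of C7 epimers) | CC1=C[C@H](OC(=O)/C=C/c2ccc(OC(C)=O)cc2)[C@@H]2[C@](C)(CC[C@@]2(O)C(C)C)CC1O | intermediate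
18 | (3R,3aS,4S,8aR)-3-hydroxy-6,8a-dimethyl-7-oxo-3-(propan-2-yl)-1,2,3,3a,4,7,8,8a-octahydroazulen-4-yl (2E)-3-[4-(acetyloxy)phenyl]prop-2-enoate | CC1=C[C@H](OC(=O)/C=C/c2ccc(OC(C)=O)cc2)[C@@H]2[C@](C)(CC[C@@]2(O)C(C)C)CC1=O | intermediate
19 | (3R,3aS,4S,8aR)-3-hydroxy-6,8a-dimethyl-7-oxo-3-(propan-2-yl)-1,2,3,3a,4,7,8,8a-octahydroazulen-4-yl (2E)-3-(4-hydroxyphenyl)prop-2-enoate | CC1=C[C@H](OC(=O)/C=C/c2ccc(O)cc2)[C@@H]2[C@](C)(CC[C@@]2(O)C(C)C)CC1=O | target

**Step count.** 10 steps in total. The longest linear sequence is 9 steps (1, 2, 3, 5, 6, 7, 8, 9, 10, from 2,5-dimethylfuran); step 4 is a one-step side branch.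

**Steps most likely to fail**

1. Step 6 (key step). The reversible aldol may settle on the cis-fused ketol that forms kinetically instead of relaxing to the trans ring fusion, or it may run on to dehydration. The fallback sets out from 11 and comes back at 13, and fixes C3 and C3a stereospecifically instead of thermodynamically. Stronger acid (3 M HCl, THF, 60 °C) hydrolyses the ketal and carries the aldol through to dehydration, giving the cross-conjugated dienone (8aS)-6,8a-dimethyl-3-(propan-2-yl)-2,7,8,8a-tetrahydroazulen-4(1H)-one F1, in which the ring-fusion carbon is trigonal. Luche reduction (NaBH4, CeCl3·7H2O, MeOH, −78 °C), with hydride entering anti to the angular methyl, should give (4R,8aS)-6,8a-dimethyl-3-(propan-2-yl)-1,2,4,7,8,8a-hexahydroazulen-4-ol F2. VO(acac)2/t-BuOOH (CH2Cl2, 0 °C) should epoxidise the tetrasubstituted C3=C3a alkene on the face of that hydroxyl, giving the 3,3a-epoxy-6,8a-dimethyl-3-(propan-2-yl)-1,2,3,3a,4,7,8,8a-octahydroazulen-4-ol with epoxide, 4-hydroxyl and angular methyl all β F3. BF3·OEt2 (CH2Cl2, −78 °C) then triggers a semipinacol 1,2-hydride shift from C4 to C3a, anti to the breaking C3a–O bond. This delivers 13 with C3a–H α and the 3-hydroxyl β.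

2. Step 3. Under hot acid the cross-conjugated dienone may isomerise to its linearly conjugated 2,4-isomer, or the ether bridge may open incompletely. The fallback sets out from 5 and comes back at 6, and replaces the acid-driven equilibrium by stepwise eliminations under kinetic control. TMSOTf/Et3N (CH2Cl2, 0 °C) opens the bridge through the silyl enol ether to racemic 3,6-dimethyl-6-(trimethylsilyloxy)cyclohept-2-en-1-one F4. HF·pyridine (THF, 0 °C) frees racemic 6-hydroxy-3,6-dimethylcyclohept-2-en-1-one F5. Trifluoroacetic anhydride/pyridine/DMAP gives 1,4-dimethyl-5-oxocyclohept-3-en-1-yl trifluoroacetate F6, and DBU (CH2Cl2, 23 °C) eliminates it by E1cB to 6.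

3. Step 7. Exchange of the hindered tertiary hydroxyl onto boron may be too slow, so that hydride delivery is not directed and face selectivity at C4 (or 1,2- versus 1,4-selectivity) is lost. The fallback sets out from 13 and comes back at 16, and uses external hydride followed by inversion. Luche reduction (NaBH4, CeCl3·7H2O, MeOH, −78 °C), with attack anti to the angular methyl, should give the 4-epimeric diol (3R,3aS,4R,8aS)-6,8a-dimethyl-3-(propan-2-yl)-1,2,3,3a,4,7,8,8a-octahydroazulene-3,4-diol F7. Mitsunobu esterification with 15 (PPh3, DIAD, toluene, 0 °C) inverts C4 and gives 16 directly.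

**Further compounds**
F1 | step 6 | (8aS)-6,8a-dimethyl-3-(propan-2-yl)-2,7,8,8a-tetrahydroazulen-4(1H)-one | CC1=CC(=O)C2=C(C(C)C)CC[C@]2(C)CC1
F2 | step 6 | (4R,8aS)-6,8a-dimethyl-3-(propan-2-yl)-1,2,4,7,8,8a-hexahydroazulen-4-ol | CC1=C[C@@H](O)C2=C(C(C)C)CC[C@]2(C)CC1
F3 | step 6 | 3,3a-epoxy-6,8a-dimethyl-3-(propan-2-yl)-1,2,3,3a,4,7,8,8a-octahydroazulen-4-ol (epoxide, 4-OH and 8a-methyl all β) | CC1=C[C@@H](O)[C@]23O[C@@]2(C(C)C)CC[C@]3(C)CC1
F4 | step 3 | 3,6-dimethyl-6-(trimethylsilyloxy)cyclohept-2-en-1-one (racemic) | CC1=CC(=O)CC(C)(O[Si](C)(C)C)CC1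
F5 | step 3 | 6-hydroxy-3,6-dimethylcyclohept-2-en-1-one (racemic) | CC1=CC(=O)CC(C)(O)CC1
F6 | step 3 | 1,4-dimethyl-5-oxocyclohept-3-en-1-yl trifluoroacetate (racemic) | CC1=CC(=O)CC(C)(OC(=O)C(F)(F)F)CC1
F7 | step 7 | (3R,3aS,4R,8aS)-6,8a-dimethyl-3-(propan-2-yl)-1,2,3,3a,4,7,8,8a-octahydroazulene-3,4-diol | CC1=C[C@@H](O)[C@@H]2[C@](C)(CC[C@@]2(O)C(C)C)CC1
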